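The readings were generated by integration on assumed constants; scatter was added.

**The dose.** If starting material falls pseudo-first-order, what is left after time t is exp(−kt), so one number, kt, carries its fate. The flasks differ in initiator charge c, so you need k as a function of c.

| flask | starting material | partner | initiator | remark | time |
|---|---|---|---|---|---|
| larch | 0.33 M | 0.396 M | 40 mM | run made earlier |  |
| alder | 0.33 M | 0.396 M | 460 mM | run made earlier |  |
| alpha | 0.33 M | 0.396 M | 33 mM |  | 1.5 h |
| beta | 0.33 M | 0.396 M | 99 mM |  | 1.5 h |
| theta | 0.33 M | 0.396 M | 300 mM |  | 1.5 h |

| run | time / min | target / % | isomer of the product / % | starting material / % | first chain carrier / % |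
|---|---|---|---|---|---|
| larch | 8.00 | 4.3 | 0.6 | 94.4 | 1.8 |
| larch | 15.0 | 8.9 | 3.2 | 86.0 | 1.6 |
| larch | 25.0 | 12.8 | 6.2 | 80.0 | 1.0 |
| larch | 50.0 | 22.8 | 7.5 | 63.8 | 0 |
| larch | 90.0 | 42.4 | 10.8 | 47.2 | 0 |
| alder | 8.00 | 16.5 | 5.4 | 76.1 | 0.1 |
| alder | 15.0 | 28.5 | 11.6 | 59.8 | 1.2 |
| alder | 25.0 | 42.1 | 17.1 | 39.0 | 1.6 |
| alder | 50.0 | 68.4 | 20.7 | 9.7 | 1.5 |
| alder | 90.0 | 88.7 | 14.2 | 0 | 1.3 |

(each reading ± 1 percentage point)

- a reading or a percentage of target counts all its forms, free or not

1. which of these there is most of at the end, counted by the starting material in it, alpha (isomer of the product / target / first chain carrier / starting material)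
2. which of these there is most of at the end, counted by the starting material in it, beta (isomer of the product / target / first chain carrier / starting material)
3. which of these there is most of at the end, counted by the starting material in it, theta (isomer of the product / target / first chain carrier / starting material)
4. the largest of these amounts at the end, in percent of the starting material charged, alpha
5. the largest of these amounts at the end, in percent of the starting material charged, beta
6. the largest of these amounts at the end, in percent of the starting material charged, theta

**Two rounds.** Larch's last reading gives k = 0.00834 /min, and alder's reading at 50.0 min gives 0.0467 /min. For a first round, try the square root of c, as a radical chain suggests. Carried from larch to alder, it leaves 24.3%, but alder reads 9.7%. So go round again and put the readings back in: the order in c comes out as n = 0.705. Now D = kL(c/cL)ⁿt, with cL larch's charge, and alpha comes to 0.656. This is the dose, the number of factors of e by which the flask's time reduces its starting material.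

**Reading it.** A dose below 0.693 leaves more than half, and alpha's does, so I expect starting material to lead there at 51.9%. Beta's dose is 1.42 and theta's 3.11, leaving 24.2% and 4.46%. Taking isomer of the product at alder's last reading, 14.2%, I get target at 61.7% in beta and 81.3% in theta, leading both.

**Is one number enough?** Not quite. Alder's mean k rises from 0.0377 /min at 25.0 min to 0.0467 /min, so theta, nearest alder, should end below its exp(−D).

**Forecast and flask.** The forecast gives 50%, 58% and 77% for the same leaders, on an order “close to the square root expected for a radical chain”, and my beta and theta figures stand above its. The flasks give starting material at 51.5% in alpha, target at 58.5% in beta and target at 83.0% in theta.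

    starting material + second chain carrier → released group + first chain carrier (k = 1.10 × 10⁵ /M/min)
    2 first chain carrier → ended chains A (k = 2.00 × 10⁶ /M/s)
    starting material + initiating radical → capped initiator + first chain carrier (k = 45000 /M/s)
    crystals ⇌ target, rate k4*(cs4 - [target]) while solid is left; crystals form when [target] > cs4 (solubility = 5.40 mM, k = 0.0760 /min)
    target ⇌ isomer of the product (K = 1.50, k = 0.0790 /min)
    initiator → 2 initiating radical (k = 0.00230 /min)
    2 second chain carrier → ended chains B (k = 3.00 × 10⁸ /M/s)
    partner → decomposed reagent (k = 0.00220 /min)
    partner + first chain carrier → target + second chain carrier (k = 20000 /M/s)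

**The dose tested.** Alpha's dose gave 51.9% against 51.5%. Theta's, 3.11, gave 4.46%, yet theta holds 0.560%, and the difference in initiator is the main reason it lies 51 percentage points under alpha's 51.5%. Capped initiator stands in theta at 0.112 M at the end, a third of the starting material charged, and each one marks a starting material taken by initiating radical, not by second chain carrier. Beta's neighbour with 1.3 M of starting material has beta's dose, 1.42, which leaves 24.2%, but with partner at 0% of its charge it keeps 68.5%.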